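The rate constants were set for the occasion, and the outcome is calculated.

One equivalent of E is the unit I price this flask in: J consumes that equivalent in step 1, and J also traps Z in step 3.

common to all: time 12 h

| run | J | E | remark |
|---|---|---|---|
| gamma | 42 mM (in portions, 4, over 8.0 h) | 1.80 equiv | first portion at the start, last at 8.0 h |
| theta | 42 mM (fed, over 8.0 h) | 1.80 equiv | all else is in the flask from the start; the feed brings no volume worth counting |
| epsilon | 42 mM | 1.80 equiv | everything together at the start |
| eta | 42 mM | 1.80 equiv (fed, over 8.0 h) | all else is in the flask from the start; the feed brings no volume worth counting |

    J + E → X + Q (k1 = 0.32 /M/min)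
    E + X → Z + Q (k2 = 0.016 /M/min)
    J + Z → J.Z (k3 = 0.19 /M/min)

- a species is counted by the J in it: one J.Z counts as two
- run time (gamma): 12 h

* the flask that comes out highest in share of Z in Z plus J.Z, or "all alike" when all lie within 1.5 percentage points (gamma / theta / epsilon / eta / all alike)
* share of Z in Z plus J.Z at the end, gamma
* share of Z in Z plus J.Z at the end, theta
* share of Z in Z plus J.Z at the end, epsilon
* share of Z in Z plus J.Z at the end, eta

I hand over a flask where J and E make X, and X slowly makes Z. I call the toll 0.481: k3/k1, a selectivity factor, times the natural log of [E] before over [E] after one equivalent has gone. Step 2 is left aside, and dosing doesn't enter. If Z stood before J passed, exp(-toll) of it would survive; a trapped Z counts double, so the share's low end is 44.7%. Z made after J has passed pays nothing, so the high end is 100%.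

Expect epsilon near the top, since J's half-life of 0.48 h there is far shorter than the 9.6 h of X by step 2. Don't split epsilon's J: later portions would meet Z already made and pay the toll on it. I put eta next, with gamma and theta lowest, and I can't part those two.

The forecast says epsilon, with gamma 69%, theta 67%, epsilon 90% and eta 83%, on the ground that “all the J is gone early, before much Z exists”. Unlike me, it ranks gamma above theta.

The simulation gives epsilon: gamma 69.9%, theta 73.0%, epsilon 90.2%, eta 81.7%. Theta stands 6 percentage points above the forecast and above gamma. Gamma lies between its low end of 44.7% and the top. Give gamma only 1.10 equiv of E and the toll grows to 1.42, which lowers the low end to 13.7%. That neighbouring flask ends at 44.4%, with Z at 5.76% of the J charged.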